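(All runs are calculated with made-up constants; the scatter is artificial.)

The ratio of D to X reads 0.846 at the first reading of the south run, at 32 °C, and 0.364 at the first reading of the south-west run, at 49 °C, though J and G differ between them too. That ratio hints which way heat leans, but the asked share also carries L, and L climbs through the readings of both runs.

in all of them: Q 10 mM

|  | J | G | temperature | remark | time |
|---|---|---|---|---|---|
| north | 20 mM | 0.67 mM | 32 °C | run made earlier |  |
| south-west | 30 mM | 0.67 mM | 49 °C | run made earlier |  |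
| south | 40 mM | 0.34 mM | 32 °C | run made earlier |  |
| oak | 40.0 mM | 0.67 mM | 25 °C |  | 1.0 h |
| cedar | 40.0 mM | 0.67 mM | 55 °C |  | 1.0 h |
| larch | 40.0 mM | 0.67 mM | 40 °C |  | 1.0 h |

| run | time / min | D / % | X / % | L / % |
|---|---|---|---|---|
| north | 4.00 | 24 | 31 | 1 |
| north | 6.00 | 23 | 32 | 0 |
| north | 10.0 | 27 | 31 | 0 |
| north | 20.0 | 24 | 30 | 2 |
| north | 30.0 | 23 | 32 | 5 |
| north | 50.0 | 25 | 32 | 6 |
| south-west | 2.50 | 16 | 44 | 3 |
| south-west | 5.00 | 16 | 41 | 4 |
| south-west | 8.00 | 15 | 41 | 7 |
| south-west | 10.0 | 16 | 39 | 7 |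
| south-west | 12.0 | 15 | 37 | 7 |
| south-west | 15.0 | 12 | 39 | 10 |
| south | 4.00 | 33 | 39 | 1 |
| south | 8.00 | 33 | 40 | 2 |
| south | 15.0 | 32 | 41 | 2 |
| south | 25.0 | 31 | 40 | 4 |
| south | 50.0 | 28 | 37 | 7 |

(scatter of a reading: 1.5 percentage points)

1. the best flask by share of D in all that became D or X or L; "all alike" if 1.5 percentage points covers them all (oak / cedar / larch / all alike)
2. share of D in all that became D or X or L, oak
3. share of D in all that became D or X or L, cedar
4. share of D in all that became D or X or L, larch

I treat all that is not yet L as one pool. J is charged in excess, so I take the loss as pseudo-first-order. L then follows a closed form: L equals the whole charge times one minus exp(−constant × time).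

The L readings of the south run give 0.00136 min⁻¹ for the drain constant, the fraction of the pool that becomes L each minute. The south-west run gives 0.00599 min⁻¹.

A second way reads the same constant from the fall of D plus X. It gives 0.00222 min⁻¹ and 0.0130 min⁻¹. The two ways part. But the second sums two peaks at each end, so in the south-west run its scatter is 0.00471 min⁻¹ against 0.00170 min⁻¹ for the L way. I keep the L way.

Read as if temperature alone parted the two runs, the two constants give an apparent activation energy of 71.3 kJ mol⁻¹. My L after 1.0 h is then 4.13% in oak, 15.4% in larch and 44.3% in cedar. The south-west run held 30 mM of J, not 40.0 mM, so I read the hot figures as a low guess. My L is higher in cedar than in oak, and the ratio read is lower in the hotter run, so I rank oak first.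

The forecast says 49% for oak, 27% for larch and 8% for cedar, so oak; among its grounds is that “L grows slowly and irreversibly from the pool”. Its L is about 18% in larch and about 55% in cedar, which differs from mine.

The flasks give 46.5% in oak, 27.4% in larch and 8.57% in cedar, so oak is best.

    2 G → Z (k = 1.95 M⁻¹ s⁻¹, Ea = 56.0 kJ mol⁻¹)
    D + G ⇌ X + G, rate k2*[G]*[D] forward; the back reaction follows from the equilibrium constant (k = 2.01 M⁻¹ s⁻¹, Ea = 51.0 kJ mol⁻¹)
    Q + J → L (k = 0.00132 M⁻¹ s⁻¹, Ea = 74.0 kJ mol⁻¹)
    Q + J ⇌ D (K = 48.0 M⁻¹, k = 0.395 M⁻¹ s⁻¹, Ea = 44.0 kJ mol⁻¹, ΔH = −32.0 kJ mol⁻¹)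
    Q + J ⇌ X (K = 50.0 M⁻¹, k = 0.168 M⁻¹ s⁻¹, Ea = 65.0 kJ mol⁻¹, ΔH = −4.00 kJ mol⁻¹)
    (constants at 25 °C)

In larch, Q + J and X relax in 0.346 min by that step alone, both ways together, short against 1.0 h, and L of 17.7% at 1.00 h makes the drain constant 0.00325 min⁻¹. Carried to 15 min, that constant gives L of 4.76%, and the larch flask read at that time holds 4.93%.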